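## Retrosynthetic overview

- The target is disconnected at the aryl ether C–O bond to a (2R,3S)-epoxy-phenol: the 4'-phenoxide opens the epoxide 5-exo-tet with inversion at the secondary carbon.
- That epoxide comes from phenol-directed, catalyst-controlled epoxidation of the proximal side-chain olefin of the unprotected neryl chalcone. The dihydrofuran ring is the only ring made, and it is closed last, in the same flask, together with both stereocentres.
- The neryl chalcone comes from a protecting-group-free Claisen–Schmidt condensation of 3'-neryl-2',4'-dihydroxyacetophenone with 4-hydroxybenzaldehyde.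
- The neryl ketone comes from C3'-selective C-alkylation of 2',4'-dihydroxyacetophenone with neryl bromide, made from nerol.

Assumption: the SMILES is read as (2S) at the ring carbon and (2S) at the side-chain carbinol. This pair corresponds to anti addition of the two oxygens across a (Z)-olefin, so the neryl chain is used; the same sequence on the (E)-geranyl compound xanthoangelol would give the (2S,2'R)/(2R,2'S) series.

Locants: 2', 4' and so on refer to the ketone-bearing ring A; 2'', 3'' and so on refer to the C10 side chain.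

## Route

Step 1
Reactants: 1 nerol, (2Z)-3,7-dimethylocta-2,6-dien-1-ol
Product: 2 neryl bromide, (2Z)-1-bromo-3,7-dimethylocta-2,6-diene
Conditions: PBr3 (0.4 equiv), Et2O, −10 → 0 °C, 30 min; cold aq. NaHCO3 wash; used crude at once
Reagents that add atoms: phosphorus tribromide, BrP(Br)Br
Why: Alcohol-to-bromide conversion with PBr3, an SN2 displacement of the dibromophosphite at the primary allylic carbon that keeps the (Z)-olefin at low temperature.

Step 2
Reactants: 3 2',4'-dihydroxyacetophenone, 1-(2,4-dihydroxyphenyl)ethan-1-one (2 equiv); 2 neryl bromide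
Product: 4 1-{3-[(2Z)-3,7-dimethylocta-2,6-dien-1-yl]-2,4-dihydroxyphenyl}ethan-1-one
Conditions: 10% aq. KOH, 0 °C → rt, 16 h; then HCl to pH 4
Reagents that add atoms: none
Why: Nuclear C-alkylation of a phenoxide in water, where the hydrogen-bonded oxygens are poor nucleophiles and the soft allylic bromide is attacked by C3', the most electron-rich carbon between the two oxygens, in an SN2 step that keeps the (Z)-olefin.

Step 3
Reactants: 4 neryl ketone; 5 4-hydroxybenzaldehyde (1.5 equiv)
Product: 7 (2E)-1-{3-[(2Z)-3,7-dimethylocta-2,6-dien-1-yl]-2,4-dihydroxyphenyl}-3-(4-hydroxyphenyl)prop-2-en-1-one, via aldol adduct 6 (not isolated)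
Conditions: KOH (50% aq., 15 equiv), EtOH, N2, 0 °C → rt, 48 h; then cold 1 M HCl to pH 4
Reagents that add atoms: none
Why: Claisen–Schmidt condensation, in which the ketone enolate adds to the non-enolisable aldehyde and E1cB loss of water from the racemic aldol 6 gives the thermodynamically preferred (E)-enone, while the isolated (Z)-olefin and the chelated 2'-OH are inert to aqueous base.

Step 4
Reactants: 7 neryl chalcone
Product: 9 (2E)-1-{(2S)-4-hydroxy-2-[(2S)-2-hydroxy-6-methylhept-5-en-2-yl]-2,3-dihydro-1-benzofuran-5-yl}-3-(4-hydroxyphenyl)prop-2-en-1-one, via (2R,3S)-epoxide 8 (not isolated)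
Conditions: VO(OiPr)3 (5 mol%), (R,R)-N,N'-dihydroxy-N,N'-bis(diphenylacetyl)cyclohexane-1,2-diamine (6 mol%), cumene hydroperoxide (1.2 equiv), toluene, 0 °C; then Me2S (0.5 equiv); then DBU (0.3 equiv), MeOH, rt
Reagents that add atoms: cumene hydroperoxide, CC(C)(OO)c1ccccc1
Why: Proposed new method: an ortho-phenol binds pentavalent vanadium as an aryloxide beside the alkylperoxide inside the C2-symmetric bishydroxamate pocket (the 4'-OH and 2'-OH are related by a local two-fold axis, so both should select the same olefin face), oxygen is delivered only to the proximal 2'',3''-olefin because the remote 6'',7''-olefin and the electron-poor enone are not touched by this hydroxyl-directed electrophilic oxidant, and after Me2S has destroyed surplus peroxide DBU ionises the most acidic 4'-OH, whose phenoxide opens (2R,3S)-epoxide 8 by 5-exo-tet SN2 attack at the secondary carbon with inversion while the tertiary C–O bond is retained, so the (Z)-geometry is translated into the (2S) ring carbon and the (2S) carbinol; the closest known reactions are the VO(acac)2/t-BuOOH epoxidation–cyclisation of 2-(2-alkenyl)phenols (racemic) and the vanadium–bishydroxamic acid asymmetric epoxidation of homoallylic alcohols, and since the sense of induction with a phenol as directing group has no precedent the (R,R)-ligand is a working choice that must be proven on the first batch.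

## Compound list

1 | nerol, (2Z)-3,7-dimethylocta-2,6-dien-1-ol | CC(C)=CCC/C(C)=C\CO | starting material
2 | neryl bromide, (2Z)-1-bromo-3,7-dimethylocta-2,6-diene | CC(C)=CCC/C(C)=C\CBr | intermediate
3 | 2',4'-dihydroxyacetophenone | CC(=O)c1ccc(O)cc1O | starting material
4 | 1-{3-[(2Z)-3,7-dimethylocta-2,6-dien-1-yl]-2,4-dihydroxyphenyl}ethan-1-one | CC(C)=CCC/C(C)=C\Cc1c(O)ccc(C(C)=O)c1O | intermediate
5 | 4-hydroxybenzaldehyde | O=Cc1ccc(O)cc1 | starting material
6 | 1-{3-[(2Z)-3,7-dimethylocta-2,6-dien-1-yl]-2,4-dihydroxyphenyl}-3-hydroxy-3-(4-hydroxyphenyl)propan-1-one (racemic aldol adduct, not isolated) | CC(C)=CCC/C(C)=C\Cc1c(O)ccc(C(=O)CC(O)c2ccc(O)cc2)c1O | intermediate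
7 | (2E)-1-{3-[(2Z)-3,7-dimethylocta-2,6-dien-1-yl]-2,4-dihydroxyphenyl}-3-(4-hydroxyphenyl)prop-2-en-1-one | CC(C)=CCC/C(C)=C\Cc1c(O)ccc(C(=O)/C=C/c2ccc(O)cc2)c1O | intermediate
8 | (2E)-1-[2,4-dihydroxy-3-({(2R,3S)-3-methyl-3-(4-methylpent-3-en-1-yl)oxiran-2-yl}methyl)phenyl]-3-(4-hydroxyphenyl)prop-2-en-1-one (not isolated) | CC(C)=CCC[C@]1(C)O[C@@H]1Cc2c(O)ccc(C(=O)/C=C/c3ccc(O)cc3)c2O | intermediate
9 | (2E)-1-{(2S)-4-hydroxy-2-[(2S)-2-hydroxy-6-methylhept-5-en-2-yl]-2,3-dihydro-1-benzofuran-5-yl}-3-(4-hydroxyphenyl)prop-2-en-1-one | CC(C)=CCC[C@](C)(O)[C@@H]1Cc2c(ccc(C(=O)/C=C/c3ccc(O)cc3)c2O)O1 | target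

## Step count and risks

Total step count: 4. Longest linear sequence: 4 steps (1 → 2 → 4 → 7 → 9).

**Step 4 (highest risk).** The risks are:
- the level and sense of induction are unproven for a phenol directing group;
- the triphenolic chalcone, in particular its o-hydroxyaryl ketone chelate, may displace the ligand and open a racemic background path;
- acid-type 6-endo opening of 8 to a chroman-3-ol may occur before the base is added;
- the 2'-oxygen may attack instead of the 4'-oxygen, which would show as loss of the chelated OH signal near 13 ppm.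

The absolute configuration of the first batch is assigned by ECD against the calculated spectrum or by X-ray of a 4-bromobenzoate. If the mirror image is formed, the (S,S)-ligand is used.

Fallback: this sets out from 7 and gives up asymmetric catalysis for resolution. The non-chiral phenol-directed system VO(acac)2 (2 mol%)/t-BuOOH in CH2Cl2 is used, surplus peroxide is destroyed with Me2S, and DBU closes the ring. This gives 8 together with its mirror-image epoxide, (2S,3R)-epoxide F7, and from these 9 together with its enantiomer, the (2R,2'R)-dihydrobenzofuran F8. Preparative chromatography on a chiral stationary phase (supercritical CO2/MeOH) separates 9 from F8, so the fallback comes back to the route at 9. The racemate is needed in any case as the reference for the enantiomer assay.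

**Step 2.** The risks are alkylation at C5' or at oxygen, double alkylation, and solvolysis of 2 to nerol, linalool and α-terpineol. A yield of about 25–35% is expected.

Fallback: this sets out from 2 and replaces phenoxide alkylation by directed ortho-metalation. 1,3-Bis(methoxymethoxy)benzene F1 is lithiated between the two oxygens (n-BuLi, THF, 0 °C) and alkylated with 2 in the presence of CuI (10 mol%). This gives 2-[(2Z)-3,7-dimethylocta-2,6-dien-1-yl]-1,3-bis(methoxymethoxy)benzene F2, with SN2 attack at the primary carbon keeping the (Z)-olefin. A second ortho-lithiation (n-BuLi, TMEDA, THF, −20 °C) and quench with N-methoxy-N-methylacetamide gives 1-{3-[(2Z)-3,7-dimethylocta-2,6-dien-1-yl]-2,4-bis(methoxymethoxy)phenyl}ethan-1-one F3. HCl in MeOH at 40 °C removes both acetals, and the fallback comes back to the route at 4.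

**Step 3.** The risks are that the phenoxide of 5 is a weak electrophile, that the polyanion of 4 enolises slowly, and that some flavanone forms on acidification.

Fallback: this sets out from 4 and uses a protected condensation. The non-chelated 4'-OH is masked (MOMCl, K2CO3, acetone) to give 1-{3-[(2Z)-3,7-dimethylocta-2,6-dien-1-yl]-2-hydroxy-4-(methoxymethoxy)phenyl}ethan-1-one F4. Aldehyde 5 is converted into 4-(methoxymethoxy)benzaldehyde F5 (MOMCl, iPr2NEt, CH2Cl2). Condensation of F4 with F5 (KOH, EtOH/H2O, rt) gives (2E)-1-{3-[(2Z)-3,7-dimethylocta-2,6-dien-1-yl]-2-hydroxy-4-(methoxymethoxy)phenyl}-3-[4-(methoxymethoxy)phenyl]prop-2-en-1-one F6. 3 M HCl in MeOH at 40 °C removes both acetals, and the fallback comes back to the route at 7.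

## Further compounds

F1 | step 2 | 1,3-bis(methoxymethoxy)benzene | COCOc1cccc(OCOC)c1
F2 | step 2 | 2-[(2Z)-3,7-dimethylocta-2,6-dien-1-yl]-1,3-bis(methoxymethoxy)benzene | CC(C)=CCC/C(C)=C\Cc1c(OCOC)cccc1OCOC
F3 | step 2 | 1-{3-[(2Z)-3,7-dimethylocta-2,6-dien-1-yl]-2,4-bis(methoxymethoxy)phenyl}ethan-1-one | CC(C)=CCC/C(C)=C\Cc1c(OCOC)ccc(C(C)=O)c1OCOC
F4 | step 3 | 1-{3-[(2Z)-3,7-dimethylocta-2,6-dien-1-yl]-2-hydroxy-4-(methoxymethoxy)phenyl}ethan-1-one | CC(C)=CCC/C(C)=C\Cc1c(OCOC)ccc(C(C)=O)c1O
F5 | step 3 | 4-(methoxymethoxy)benzaldehyde | COCOc1ccc(C=O)cc1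
F6 | step 3 | (2E)-1-{3-[(2Z)-3,7-dimethylocta-2,6-dien-1-yl]-2-hydroxy-4-(methoxymethoxy)phenyl}-3-[4-(methoxymethoxy)phenyl]prop-2-en-1-one | CC(C)=CCC/C(C)=C\Cc1c(OCOC)ccc(C(=O)/C=C/c2ccc(OCOC)cc2)c1O
F7 | step 4 | (2E)-1-[2,4-dihydroxy-3-({(2S,3R)-3-methyl-3-(4-methylpent-3-en-1-yl)oxiran-2-yl}methyl)phenyl]-3-(4-hydroxyphenyl)prop-2-en-1-one | CC(C)=CCC[C@@]1(C)O[C@H]1Cc2c(O)ccc(C(=O)/C=C/c3ccc(O)cc3)c2O
F8 | step 4 | (2E)-1-{(2R)-4-hydroxy-2-[(2R)-2-hydroxy-6-methylhept-5-en-2-yl]-2,3-dihydro-1-benzofuran-5-yl}-3-(4-hydroxyphenyl)prop-2-en-1-one | CC(C)=CCC[C@@](C)(O)[C@H]1Cc2c(ccc(C(=O)/C=C/c3ccc(O)cc3)c2O)O1
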